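**Plan**

- The retrosynthesis first opens the pyranone ring at C3–C4. C3 is an enolisable carbon alpha to the lactone carbonyl C2 and carries the triene chain; C4 is a carbonyl-derived carbon held on the benzo ring ortho to the ring oxygen O1. The cut therefore leaves a methyl O-acylsalicylate.
- Further cuts: the benzoate C–O bond, the C–O bond at the chain terminus (allylic C–H oxidation), the aryl ester C–O bond (methyl salicylate plus a C17 acid) and the C2–C3 bond of that acid (acetic acid dianion plus farnesyl bromide).
- Forward: farnesol is brominated, extended by two carbons, esterified with methyl salicylate, oxidised at the terminal methyl group and benzoylated. The pyranone, the only ring made, is closed in the last step.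
- Stereochemistry: there is no stereocentre. The two inner E alkenes are bought with (2E,6E)-farnesol and never touched; the terminal E alkene results from E-selective SeO2 oxidation of the methyl group trans to the chain.

Key step: step 6

Assumption: isomerically pure (2E,6E)-farnesol is used, and the target is drawn as its 4-hydroxy-2H-chromen-2-one tautomer.

**Route**

Step 1
Reactants: 1 (2E,6E)-farnesol
Product: 2 (2E,6E)-farnesyl bromide
Conditions: PBr3 (0.4 equiv), Et2O, 0 °C; used crude at once
Reagents that add atoms: phosphorus tribromide, BrP(Br)Br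
Why: PBr3 turns the primary allylic alcohol into a phosphite leaving group that bromide displaces in an SN2 reaction at 0 °C, the standard preparation of farnesyl bromide, which leaves both trisubstituted E alkenes and the allylic regiochemistry unchanged.

Step 2
Reactants: 2 (2E,6E)-farnesyl bromide; 3 acetic acid
Product: 6 (4E,8E)-5,9,13-trimethyltetradeca-4,8,12-trienoic acid, via dilithioacetate 4 (not isolated), via lithium carboxylate 5 (not isolated)
Conditions: AcOH (1.5 equiv), LiN(iPr)2 (3.1 equiv), THF–DMPU, 0 → 45 °C; then 2, 0 °C → rt; 1 M HCl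
Reagents that add atoms: none
Why: The enediolate (dianion) of acetic acid is C-alkylated by the reactive primary allylic bromide in an SN2 displacement at the unhindered CH2 terminus, a known two-carbon homologation of prenyl-type bromides that keeps the alkene geometry, and acidification releases the acid.

Step 3
Reactants: 6 (4E,8E)-5,9,13-trimethyltetradeca-4,8,12-trienoic acid; 7 methyl salicylate
Product: 9 methyl 2-{[(4E,8E)-5,9,13-trimethyltetradeca-4,8,12-trienoyl]oxy}benzoate, via acid chloride 8 (not isolated)
Conditions: (COCl)2, N,N-dimethylformamide (cat.), CH2Cl2, 0 °C → rt, evaporate; then 7, NEt3, 4-(dimethylamino)pyridine (cat.), CH2Cl2, 0 °C → rt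
Reagents that add atoms: none
Why: Oxalyl chloride with catalytic formamide (Vilsmeier-type activation) gives the acid chloride under mild conditions, and amine-mediated acylation of the hydrogen-bonded phenol (nucleophilic acyl substitution of the Einhorn type) is the usual entry to methyl O-acylsalicylates, with no competing nucleophile in either partner.

Step 4
Reactants: 9 methyl 2-{[(4E,8E)-5,9,13-trimethyltetradeca-4,8,12-trienoyl]oxy}benzoate
Product: 10 methyl 2-{[(4E,8E,12E)-14-hydroxy-5,9,13-trimethyltetradeca-4,8,12-trienoyl]oxy}benzoate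
Conditions: SeO2 (0.3 equiv), t-BuOOH (70% aq., 2.5 equiv), salicylic acid (0.1 equiv), CH2Cl2, 0 °C → rt; stopped before full conversion, 9 recycled
Reagents that add atoms: selenium dioxide, O=[Se]=O (delivers the oxygen); tert-butyl hydroperoxide, CC(C)(C)OO (terminal oxidant that replenishes it)
Why: The SeO2-catalysed allylic oxidation (Riley oxidation: ene reaction followed by a [2,3]-sigmatropic shift) is known to pick the sterically most exposed terminal isopropylidene of polyprenyl chains and to oxidise the methyl group trans to the chain, which fixes the new hydroxymethyl-bearing alkene as E, while the esters and the arene are inert to this neutral oxidant.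

Step 5
Reactants: 10 methyl 2-{[(4E,8E,12E)-14-hydroxy-5,9,13-trimethyltetradeca-4,8,12-trienoyl]oxy}benzoate; 11 benzoyl chloride
Product: 12 methyl 2-{[(4E,8E,12E)-14-(benzoyloxy)-5,9,13-trimethyltetradeca-4,8,12-trienoyl]oxy}benzoate
Conditions: 11 (1.2 equiv), pyridine, CH2Cl2, 0 °C
Reagents that add atoms: none
Why: Einhorn-type acylation of the primary allylic alcohol by benzoyl chloride in pyridine is fast at 0 °C and needs no stronger acyl-transfer catalyst, so the activated aryl ester and the methyl ester are not transacylated.

Step 6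
Reactants: 12 methyl 2-{[(4E,8E,12E)-14-(benzoyloxy)-5,9,13-trimethyltetradeca-4,8,12-trienoyl]oxy}benzoate
Product: 14 E-omega-benzoyloxyferulenol [(2E,6E,10E)-12-(4-hydroxy-2-oxo-2H-chromen-3-yl)-2,6,10-trimethyldodeca-2,6,10-trien-1-yl benzoate], via lithium coumarinolate 13 (not isolated)
Conditions: LiN(SiMe3)2 (2.2 equiv), THF (dilute), −78 → −20 °C; then 1 M HCl at −20 °C
Reagents that add atoms: none
Why: LiN(SiMe3)2 removes a proton from the CH2 alpha to the aryl ester carbonyl (future C3), the enolate adds to the neighbouring methyl ester carbonyl (future C4), and collapse of the adduct with loss of methoxide forms the C3–C4 bond and a chromane-2,4-dione that is deprotonated at once to the lithium 4-olate 13 and protonated on acidic work-up. The closest known reaction type is the intramolecular Claisen (Dieckmann-type) condensation of methyl O-acylsalicylates to 3-substituted 4-hydroxycoumarins. The pyranone ring closes in a favoured 6-(enolendo)-exo-trig mode. No stereocentre is created, and the three E alkenes are inert to the amide base and pass through unchanged. The step needs chemoselectivity, which the substrate secures because the benzoate and the aryl carboxylate have no alpha hydrogen, so only one site can enolise, and because the six-membered intramolecular closure outruns intermolecular attack of the enolate on the remote benzoate. The hindered silylamide does not add to esters, the acidic product is stored as its unreactive salt, and the low temperature with a cold acidic quench keeps lithium methoxide from transesterifying the benzoate.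

**Compound list**

1 | (2E,6E)-farnesol | CC(C)=CCC/C(C)=C/CC/C(C)=C/CO | starting material
2 | (2E,6E)-farnesyl bromide; (2E,6E)-1-bromo-3,7,11-trimethyldodeca-2,6,10-triene | CC(C)=CCC/C(C)=C/CC/C(C)=C/CBr | intermediate
3 | acetic acid | CC(=O)O | starting material
4 | dilithioacetate; dilithium ethene-1,1-bis(olate) | [Li+].[Li+].C=C([O-])[O-] | intermediate
5 | lithium (4E,8E)-5,9,13-trimethyltetradeca-4,8,12-trienoate | CC(C)=CCC/C(C)=C/CC/C(C)=C/CCC(=O)[O-].[Li+] | intermediate
6 | (4E,8E)-5,9,13-trimethyltetradeca-4,8,12-trienoic acid (farnesylacetic acid) | CC(C)=CCC/C(C)=C/CC/C(C)=C/CCC(=O)O | intermediate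
7 | methyl salicylate | COC(=O)c1ccccc1O | starting material
8 | (4E,8E)-5,9,13-trimethyltetradeca-4,8,12-trienoyl chloride | CC(C)=CCC/C(C)=C/CC/C(C)=C/CCC(=O)Cl | intermediate
9 | methyl 2-{[(4E,8E)-5,9,13-trimethyltetradeca-4,8,12-trienoyl]oxy}benzoate | CC(C)=CCC/C(C)=C/CC/C(C)=C/CCC(=O)Oc1ccccc1C(=O)OC | intermediate
10 | methyl 2-{[(4E,8E,12E)-14-hydroxy-5,9,13-trimethyltetradeca-4,8,12-trienoyl]oxy}benzoate | C/C(=C\CC/C(C)=C/CCC(=O)Oc1ccccc1C(=O)OC)CC/C=C(\C)CO | intermediate
11 | benzoyl chloride | O=C(Cl)c1ccccc1 | starting material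
12 | methyl 2-{[(4E,8E,12E)-14-(benzoyloxy)-5,9,13-trimethyltetradeca-4,8,12-trienoyl]oxy}benzoate | C/C(=C\CC/C(C)=C/CCC(=O)Oc1ccccc1C(=O)OC)CC/C=C(\C)COC(=O)c1ccccc1 | intermediate
13 | lithium 3-[(2E,6E,10E)-12-(benzoyloxy)-3,7,11-trimethyldodeca-2,6,10-trien-1-yl]-2-oxo-2H-chromen-4-olate | C/C(=C\CC/C(C)=C/Cc1c([O-])c2ccccc2oc1=O)CC/C=C(\C)COC(=O)c1ccccc1.[Li+] | intermediate
14 | E-omega-benzoyloxyferulenol; (2E,6E,10E)-12-(4-hydroxy-2-oxo-2H-chromen-3-yl)-2,6,10-trimethyldodeca-2,6,10-trien-1-yl benzoate | C/C(=C\CC/C(C)=C/Cc1c(O)c2ccccc2oc1=O)CC/C=C(\C)COC(=O)c1ccccc1 | target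

**Step count and risks**

Total step count: 6. Longest linear sequence: 6 steps (1 to 14).

Steps most likely to fail:

Step 4 (allylic oxidation of 9). The ene oxidation may spread over the two inner trisubstituted alkenes, run on to the enal, or slowly cleave the activated aryl ester during the long exposure to aqueous peroxide. Over-oxidised material cannot be returned with hydride while that ester is present. The fallback oxidises before the chain is extended, where the alkene next to the oxygenated carbon is deactivated and a borohydride wash-back is harmless. It sets out from 1 and comes back at 12. Compound 1 is silylated (t-BuMe2SiCl, imidazole, DMF) to tert-butyldimethylsilyl farnesyl ether F1. SeO2 (cat.) with t-BuOOH, followed by NaBH4, gives the terminal E allylic alcohol F2. Compound 11 and pyridine give the benzoate F3, and n-Bu4NF buffered with AcOH frees the allylic alcohol F4. PBr3 in Et2O gives the allylic bromide F5. This alkylates dilithioacetate 4 at −78 → −20 °C, where displacement of the allylic bromide should outrun addition to the benzoate, and acidification gives the benzoyloxy acid F6. Oxalyl chloride converts F6 into the acid chloride F7, which acylates 7 (NEt3, 4-(dimethylamino)pyridine) to give 12.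

Step 6 (ring closure). Lithium methoxide released in the condensation, or base left over on warming, may transesterify or cleave the remote benzoate before the quench. The fallback closes the ring with a base-stable silyl ether at the chain terminus and installs the benzoate last. It sets out from 10 and comes back at 14. Compound 10 is silylated (t-BuMe2SiOTf, 2,6-lutidine, CH2Cl2, −78 °C) to the silyl ether F8. LiN(SiMe3)2 in THF then closes the pyranone as in step 6 to give the silyloxy coumarin F9, and HF·pyridine in THF frees E-omega-hydroxyferulenol F10. Excess 11 in pyridine acylates both hydroxyl groups to the dibenzoate F11. Morpholine at 0 °C then removes only the enol benzoate at C4, a vinylogous anhydride far more reactive than the allylic benzoate, to give 14.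

Step 2 (dianion alkylation). The hard, poorly soluble dianion may react slowly, so that the labile allylic bromide eliminates or is attacked at its tertiary terminus (SN2′) to give a branched acid. The fallback is the malonic ester synthesis. It sets out from 2 and comes back at 6. Sodium dimethyl malonate (NaH, THF, 0 °C → rt) is alkylated by 2 to give the farnesylmalonate F12. KOH in aqueous MeOH followed by acidification gives the malonic acid F13, and heating in pyridine expels CO2 to give 6.

**Further compounds**

F1 | step 4 | tert-butyl(dimethyl){[(2E,6E)-3,7,11-trimethyldodeca-2,6,10-trien-1-yl]oxy}silane | CC(C)=CCC/C(C)=C/CC/C(C)=C/CO[Si](C)(C)C(C)(C)C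
F2 | step 4 | (2E,6E,10E)-12-[(tert-butyldimethylsilyl)oxy]-2,6,10-trimethyldodeca-2,6,10-trien-1-ol | C/C(=C\CC/C(C)=C/CO[Si](C)(C)C(C)(C)C)CC/C=C(\C)CO
F3 | step 4 | (2E,6E,10E)-12-[(tert-butyldimethylsilyl)oxy]-2,6,10-trimethyldodeca-2,6,10-trien-1-yl benzoate | C/C(=C\CC/C(C)=C/CO[Si](C)(C)C(C)(C)C)CC/C=C(\C)COC(=O)c1ccccc1
F4 | step 4 | (2E,6E,10E)-12-hydroxy-2,6,10-trimethyldodeca-2,6,10-trien-1-yl benzoate | C/C(=C\CC/C(C)=C/CO)CC/C=C(\C)COC(=O)c1ccccc1
F5 | step 4 | (2E,6E,10E)-12-bromo-2,6,10-trimethyldodeca-2,6,10-trien-1-yl benzoate | C/C(=C\CC/C(C)=C/CBr)CC/C=C(\C)COC(=O)c1ccccc1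
F6 | step 4 | (4E,8E,12E)-14-(benzoyloxy)-5,9,13-trimethyltetradeca-4,8,12-trienoic acid | C/C(=C\CC/C(C)=C/CCC(=O)O)CC/C=C(\C)COC(=O)c1ccccc1
F7 | step 4 | (4E,8E,12E)-14-(benzoyloxy)-5,9,13-trimethyltetradeca-4,8,12-trienoyl chloride | C/C(=C\CC/C(C)=C/CCC(=O)Cl)CC/C=C(\C)COC(=O)c1ccccc1
F8 | step 6 | methyl 2-{[(4E,8E,12E)-14-[(tert-butyldimethylsilyl)oxy]-5,9,13-trimethyltetradeca-4,8,12-trienoyl]oxy}benzoate | C/C(=C\CC/C(C)=C/CCC(=O)Oc1ccccc1C(=O)OC)CC/C=C(\C)CO[Si](C)(C)C(C)(C)C
F9 | step 6 | 3-{(2E,6E,10E)-12-[(tert-butyldimethylsilyl)oxy]-3,7,11-trimethyldodeca-2,6,10-trien-1-yl}-4-hydroxy-2H-chromen-2-one | C/C(=C\CC/C(C)=C/Cc1c(O)c2ccccc2oc1=O)CC/C=C(\C)CO[Si](C)(C)C(C)(C)C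
F10 | step 6 | E-omega-hydroxyferulenol; 4-hydroxy-3-[(2E,6E,10E)-12-hydroxy-3,7,11-trimethyldodeca-2,6,10-trien-1-yl]-2H-chromen-2-one | C/C(=C\CC/C(C)=C/Cc1c(O)c2ccccc2oc1=O)CC/C=C(\C)CO
F11 | step 6 | 3-[(2E,6E,10E)-12-(benzoyloxy)-3,7,11-trimethyldodeca-2,6,10-trien-1-yl]-2-oxo-2H-chromen-4-yl benzoate | C/C(=C\CC/C(C)=C/Cc1c(OC(=O)c2ccccc2)c2ccccc2oc1=O)CC/C=C(\C)COC(=O)c1ccccc1
F12 | step 2 | dimethyl 2-[(2E,6E)-3,7,11-trimethyldodeca-2,6,10-trien-1-yl]propanedioate | CC(C)=CCC/C(C)=C/CC/C(C)=C/CC(C(=O)OC)C(=O)OC
F13 | step 2 | 2-[(2E,6E)-3,7,11-trimethyldodeca-2,6,10-trien-1-yl]propanedioic acid | CC(C)=CCC/C(C)=C/CC/C(C)=C/CC(C(=O)O)C(=O)O
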